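The data were generated by integration on assumed constants; noise was put on by code.

Amounts first: blue holds Q at 0.800 of its L, so in blue Q is the limiting reagent, and each Z takes two Q. As a balance in fractions of the charge, the Q left is one minus the charge ratio of L to Q, times J plus two Z. G and any other unread form go uncounted, so this balance reads high.

the same everywhere: L 0.72 M
- Sunday's: Q 0.47 M; run made earlier
- Monday's: Q 0.91 M; run made earlier
- Saturday's: Q 1.9 M; run made earlier
- blue: Q 0.576 M; time 3.0 d
- violet: Q 0.360 M; time 3.0 d
- ochre: Q 2.16 M; time 3.0 d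

| run | time / h | Z / % | J / % |
|---|---|---|---|
| Sunday's | 6.00 | 0 | 3.8 |
| Sunday's | 20.0 | 1.2 | 6.2 |
| Sunday's | 30.0 | 2.3 | 7.2 |
| Sunday's | 48.0 | 4.5 | 7.7 |
| Monday's | 4.00 | 0 | 3.8 |
| Monday's | 10.0 | 2.1 | 8.0 |
| Monday's | 20.0 | 5.2 | 10.9 |
| Monday's | 48.0 | 12.5 | 11.3 |
| Saturday's | 12.0 | 7.4 | 14.3 |
| Saturday's | 25.0 | 19.4 | 13.3 |
| Saturday's | 40.0 | 30.5 | 10.5 |
| Saturday's | 48.0 | 36.0 | 11.1 |

(readings scatter by 0.5 percentage points)



* which of these holds the largest part of the L at the end of blue (Z / J / L / G)
* which of these holds the largest part of the L at the end of violet (Z / J / L / G)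
* which of these holds the largest part of the L at the end of ochre (Z / J / L / G)
* final Z in blue, as a percentage of the L charged

The last two readings of each run carry the argument. In Monday's run J goes from 10.9% to 11.3% while Z climbs from 5.2% to 12.5%, so over such a stretch J is treated here as a standing amount. Between those rows, the hourly Z gain divided by the mean J and by the Q the balance leaves gives 0.0447 M⁻¹ h⁻¹ for Sunday's run, 0.0334 M⁻¹ h⁻¹ for Monday's and 0.0474 M⁻¹ h⁻¹ for Saturday's. Their mean, 0.0418 M⁻¹ h⁻¹, a reading with the scatter of those runs, serves as the Z constant, the hourly Z gain per unit of J and of Q left.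

Blue's Q lies between Sunday's and Monday's. Interpolating at their last reading gives blue an estimated J of 8.57% and Z of 6.43%. The balance then puts blue's Q at 73.2% of its charge, and the constant, with J and Q held there, carries the estimate of blue's Z to 10.1%. That leaves 81.4% of blue's L for L and whatever is unread, more than J or Z holds, and the answer taken for blue is L. Violet charges less Q than Sunday's run, so L again. Ochre, started from Saturday's last Z, reaches 53.4%, so Z.

The forecast, by its own route (“fast reversible formation of J”), names L, L and Z, with 10% of Z in blue.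

    L + Q → J (k = 0.0146 M⁻¹ h⁻¹)
    L + Q → G (k = 0.00832 M⁻¹ h⁻¹)
    Q + J → Z (k = 0.0369 M⁻¹ h⁻¹)
    Q + G → Z (k = 0.00712 M⁻¹ h⁻¹)
    L + J → D (k = 0.0385 M⁻¹ h⁻¹)
    L ⇌ E (K = 0.244, k = 0.0214 h⁻¹)

Blue ends with 8.57% of Z, less than the 10.1% reckoned, while L holds 42.2% and the unread G 12.5%. From 1.50 d to 3.00 d, the constant times blue's simulated J and Q gives 3.9 percentage points of Z, and blue gained 4.3 points. Over the same span violet's J and Q give 1.8 points, and violet gained 1.9 points.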